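**Retrosynthetic overview**

1. Target 19 ⇐ triol 17 (three acetylations, then desilylation) ⇐ tetracyclic keto-alkene 14; C7 comes from equatorial methyl addition, C7' from α-epoxidation and hydride opening.
2. Key step, chosen instead of coupling two finished bicyclic halves at the central CH2–CH2 bond: the second oxepane–cyclohexanone is grown in one step on the first by an epoxonium oxa-/carbacyclization cascade of diepoxy enol silane 12 (disconnections O1–C2 and C5a–C6).
3. 12 ⇐ cross-metathesis of allyl bicycle 10 with diepoxy vinyl ketone 5 (C6–CH2 bond), then 1,4-hydrosilylation, which fixes the enol silane regiochemistry.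
4. 10 ⇐ the same cascade on enol silane 6, made from 5 by conjugate vinyl addition (central CH2–CH2 bond); 5 ⇐ (E)-geranylacetone by double Shi epoxidation and Mannich methylenation, so 5 is used twice.
5. Ring order: oxepane then cyclohexane of the half with the free 3-OH (step 5), then oxepane then cyclohexane of the 3-OAc half (step 10).

Assumption: (E)-geranylacetone is bought as the pure E isomer; the L-fructose-derived Shi ketone is a catalyst and is not numbered.

Naming: locants are those of 1-benzoxepine (O1, C2 = CMe2, C3 = CH–O, C5a = C–CH3, C6 = CH bearing the bridge, C7, C9a = CH–O), primed for the half made first (free 3-OH in the target). "Bicycle B" = (3S,5aS,6R,9aS)-3-(tert-butyldimethylsilyloxy)-2,2,5a-trimethyl-7-methylidenedecahydro-1-benzoxepin-6-yl.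

**Route**

Step 1
Reactants: 1 (E)-geranylacetone
Product: 2 (5S,6S,9S)-5,6:9,10-diepoxy-6,10-dimethylundecan-2-one
Conditions: 1,2:4,5-di-O-isopropylidene-β-L-erythro-2,3-hexodiulo-2,6-pyranose (0.4 equiv), Oxone (2KHSO5·KHSO4·K2SO4), K2CO3, Bu4NHSO4, MeCN/CH2(OMe)2/aq. Na2B4O7 (pH 10.5), 0 °C
Reagents that add atoms: potassium peroxymonosulfate [K+].[O-]S(=O)(=O)OO
Why: Shi asymmetric epoxidation: the chiral dioxirane transfers oxygen through a spiro transition state to both trisubstituted alkenes (the unactivated methyl ketone is inert), and this catalyst enantiomer gives the (S)-configured CH–O carbon at each epoxide, which fixes the later C3, C5a and C9a of both halves.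

Step 2
Reactants: 2 diepoxy ketone
Product: 3 (6S,7S,10S)-1-(dimethylamino)-6,7:10,11-diepoxy-7,11-dimethyldodecan-3-one
Conditions: LiN(i-Pr)2, THF, −78 °C; CH2=NMe2+ I−, −78 → 0 °C
Reagents that add atoms: N,N-dimethylmethyleneiminium iodide C=[N+](C)C.[I-]
Why: Mannich reaction of the kinetic enolate, formed at the methyl group at −78 °C where the amide base does not touch the trisubstituted epoxides, with the preformed iminium salt; no stereocentre is formed.

Step 3
Reactants: 3 Mannich base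
Product: 5 (6S,7S,10S)-6,7:10,11-diepoxy-7,11-dimethyldodec-1-en-3-one, via ammonium iodide 4 (not isolated)
Conditions: MeI, Et2O, rt; then aq. NaHCO3/CH2Cl2, rt
Reagents that add atoms: none
Why: Exhaustive N-methylation followed by E1cB (Hofmann-type) elimination of trimethylamine under bicarbonate gives the vinyl ketone without acid or strong base, so both epoxides survive.

Step 4
Reactants: 5 diepoxy vinyl ketone
Product: 6 (4Z,8S,9S,12S)-8,9:12,13-diepoxy-9,13-dimethyl-5-(trimethylsilyloxy)tetradeca-1,4-diene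
Conditions: CH2=CHMgBr, CuBr·SMe2 (5 mol %), TMSCl, HMPA, THF, −78 °C; Et3N, pentane work-up
Reagents that add atoms: vinylmagnesium bromide C=C[Mg]Br; chlorotrimethylsilane C[Si](C)(C)Cl
Why: Copper-catalysed, TMSCl-accelerated conjugate addition of CH2=CHMgBr: the enolate is silylated as it forms, so the enol silane is regiodefined (C=C towards the new allyl group) and mainly Z from the s-cis enone, while the hindered epoxides are inert at −78 °C.

Step 5
Reactants: 6 diepoxy enol silane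
Product: 8 (3S,5aS,6S,9aS)-6-allyl-3-hydroxy-2,2,5a-trimethyloctahydro-1-benzoxepin-7(2H)-one, via silyl ether 7 (not isolated)
Conditions: TMSOTf (1.1 equiv), 2,6-di-tert-butyl-4-methylpyridine, CH2Cl2 (0.01 M), −78 °C; then 1 M HCl, THF, 0 °C
Reagents that add atoms: none
Why: Epoxonium-triggered tandem oxa-/carbacyclization of a polyepoxide: the silylated terminal epoxide is opened at its tertiary carbon by the oxygen of the neighbouring epoxide (oxepane, C3 configuration retained), and the resulting bicyclic epoxonium ion is opened at its tertiary carbon with inversion by the enol silane through a chair transition state, which sets the trans ring fusion (5aS,9aS) and, from the Z enol silane and equilibration next to the ketone, the equatorial 6-allyl group.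

Step 6
Reactants: 8 hydroxy ketone
Product: 9 (3S,5aS,6S,9aS)-6-allyl-3-(tert-butyldimethylsilyloxy)-2,2,5a-trimethyloctahydro-1-benzoxepin-7(2H)-one
Conditions: TBSOTf, 2,6-lutidine, CH2Cl2, −78 → 0 °C
Reagents that add atoms: tert-butyldimethylsilyl triflate CC(C)(C)[Si](C)(C)OS(=O)(=O)C(F)(F)F
Why: Silyl triflate silylation of the hindered secondary alcohol masks the one hydroxyl that must be free in the target; no stereocentre changes.

Step 7
Reactants: 9 silyl ether ketone
Product: 10 (3S,5aS,6R,9aS)-6-allyl-3-(tert-butyldimethylsilyloxy)-2,2,5a-trimethyl-7-methylidenedecahydro-1-benzoxepine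
Conditions: Ph3PCH3Br, KOt-Bu, THF, 0 → 50 °C
Reagents that add atoms: methyltriphenylphosphonium bromide C[P+](c1ccccc1)(c1ccccc1)c1ccccc1.[Br-]
Why: Wittig methylenation of the cyclohexanone installs the exocyclic alkene that later becomes the 7'-methyl carbinol, and any base-induced epimerisation at C6' beforehand leads to the desired equatorial isomer.

Step 8
Reactants: 10 allyl bicycle; 5 diepoxy vinyl ketone
Product: 11 (2E,7S,8S,11S)-7,8:11,12-diepoxy-8,12-dimethyl-1-(bicycle B)tridec-2-en-4-one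
Conditions: 5 (2 equiv), second-generation Hoveyda–Grubbs catalyst RuCl2(H2IMes)(=CH–C6H4-2-Oi-Pr) (5 mol %), 1,4-benzoquinone (10 mol %), CH2Cl2, 40 °C
Reagents that add atoms: none
Why: Olefin cross-metathesis between the unhindered monosubstituted alkene and the electron-poor vinyl ketone gives the E enone selectively, while the 1,1-disubstituted methylidene group and the epoxides do not react.

Step 9
Reactants: 11 enone
Product: 12 (3Z,7S,8S,11S)-7,8:11,12-diepoxy-8,12-dimethyl-1-(bicycle B)-4-(triethylsilyloxy)tridec-3-ene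
Conditions: Et3SiH, RhCl(PPh3)3 (2 mol %), toluene, 50 °C
Reagents that add atoms: triethylsilane CC[SiH](CC)CC
Why: Rhodium-catalysed 1,4-hydrosilylation of the enone gives the silyl enol ether with its C=C fixed between the former carbonyl and α-carbons (mainly Z), under neutral conditions that leave the epoxides, the silyl ether and the hindered alkene untouched.

Step 10
Reactants: 12 diepoxy enol silane carrying bicycle B
Product: 14 1-[(3S,5aS,6S,9aS)-3-hydroxy-2,2,5a-trimethyl-7-oxodecahydro-1-benzoxepin-6-yl]-2-(bicycle B)ethane, via silyl ether 13 (not isolated)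
Conditions: TESOTf (1.1 equiv), 2,6-di-tert-butyl-4-methylpyridine, CH2Cl2 (0.005 M), −78 °C; then AcOH/THF/H2O (3:1:1), rt
Reagents that add atoms: none
Why: The same epoxonium oxa-/carbacyclization cascade as in step 5 now builds the second oxepane and cyclohexanone on the tethered substrate: C3 and C9a keep the epoxide configuration, C5a is set by inversion (trans fusion), C6 is equatorial from the Z enol silane and thermodynamically favoured next to the ketone, the remote stereocentres play no part, and aqueous acetic acid then removes only the new triethylsilyl ether.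

Step 11
Reactants: 14 keto alcohol
Product: 15 1-[(3S,5aS,6S,7R,9aS)-3,7-dihydroxy-2,2,5a,7-tetramethyldecahydro-1-benzoxepin-6-yl]-2-(bicycle B)ethane
Conditions: MeLi, CeCl3, THF, −78 °C
Reagents that add atoms: methyllithium [Li]C
Why: 1,2-Addition of CH3CeCl2 to the enolisable ketone: methyl enters along the equatorial (α) trajectory because the axial approach is blocked by the syn-axial 5a-methyl group, giving the axial 7β-hydroxyl and equatorial 7α-methyl (7R).

Step 12
Reactants: 15 diol alkene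
Product: 16 the 7'-spiro-oxirane of 15 (7'S; oxirane oxygen α and equatorial, oxirane CH2 β and axial)
Conditions: mCPBA, NaHCO3, CH2Cl2, 0 °C
Reagents that add atoms: 3-chloroperoxybenzoic acid OOC(=O)c1cccc(Cl)c1
Why: Prilezhaev epoxidation of the only alkene from its α face, anti to the syn-axial 5a'-methyl group, places the epoxide oxygen equatorial (α) at C7'.

Step 13
Reactants: 16 spiro-epoxide
Product: 17 1-[(3S,5aS,6S,7R,9aS)-3,7-dihydroxy-2,2,5a,7-tetramethyldecahydro-1-benzoxepin-6-yl]-2-[(3'S,5a'S,6'S,7'S,9a'S)-3'-(tert-butyldimethylsilyloxy)-7'-hydroxy-2',2',5a',7'-tetramethyldecahydro-1-benzoxepin-6'-yl]ethane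
Conditions: LiBHEt3, THF, 0 °C → rt
Reagents that add atoms: none
Why: SN2 opening of the spiro-epoxide by hydride at the unhindered CH2 carbon turns it into the axial 7'β-methyl group and leaves the equatorial 7'α-hydroxyl set in step 12 (7'S).

Step 14
Reactants: 17 triol
Product: 18 the 3,7,7'-tri-O-acetate of 17
Conditions: Ac2O, DMAP, Et3N, CH2Cl2, 40 °C
Reagents that add atoms: acetic anhydride CC(=O)OC(C)=O
Why: DMAP-catalysed (Steglich-type) acylation under forcing conditions esterifies the secondary 3-hydroxyl and both tertiary hydroxyls while the TBS ether stays in place; no stereocentre is touched.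

Step 15
Reactants: 18 triacetate silyl ether
Product: 19 CNP0169816.1
Conditions: HF·pyridine, pyridine, THF, 0 °C → rt
Reagents that add atoms: none
Why: Fluoride-mediated desilylation cleaves the TBS ether selectively because acetates and the ring ethers are inert to buffered HF·pyridine, releasing the free 3'-hydroxyl of the target.

**Compound list**

1 | (E)-geranylacetone, (5E)-6,10-dimethylundeca-5,9-dien-2-one | CC(=O)CC/C=C(\C)CCC=C(C)C | starting material
2 | (5S,6S,9S)-5,6:9,10-diepoxy-6,10-dimethylundecan-2-one | CC(=O)CC[C@@H]1O[C@@]1(C)CC[C@@H]1OC1(C)C | intermediate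
3 | (6S,7S,10S)-1-(dimethylamino)-6,7:10,11-diepoxy-7,11-dimethyldodecan-3-one | CN(C)CCC(=O)CC[C@@H]1O[C@@]1(C)CC[C@@H]1OC1(C)C | intermediate
4 | (6S,7S,10S)-6,7:10,11-diepoxy-N,N,N,7,11-pentamethyl-3-oxododecan-1-aminium iodide | C[N+](C)(C)CCC(=O)CC[C@@H]1O[C@@]1(C)CC[C@@H]1OC1(C)C.[I-] | intermediate
5 | (6S,7S,10S)-6,7:10,11-diepoxy-7,11-dimethyldodec-1-en-3-one | C=CC(=O)CC[C@@H]1O[C@@]1(C)CC[C@@H]1OC1(C)C | intermediate
6 | (4Z,8S,9S,12S)-8,9:12,13-diepoxy-9,13-dimethyl-5-(trimethylsilyloxy)tetradeca-1,4-diene | C=CC/C=C(\O[Si](C)(C)C)CC[C@@H]1O[C@@]1(C)CC[C@@H]1OC1(C)C | intermediate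
7 | (3S,5aS,6S,9aS)-6-allyl-2,2,5a-trimethyl-3-(trimethylsilyloxy)octahydro-1-benzoxepin-7(2H)-one | C[Si](C)(C)O[C@H]1CC[C@]2(C)[C@H](CCC(=O)[C@H]2CC=C)OC1(C)C | intermediate
8 | (3S,5aS,6S,9aS)-6-allyl-3-hydroxy-2,2,5a-trimethyloctahydro-1-benzoxepin-7(2H)-one | O[C@H]1CC[C@]2(C)[C@H](CCC(=O)[C@H]2CC=C)OC1(C)C | intermediate
9 | (3S,5aS,6S,9aS)-6-allyl-3-(tert-butyldimethylsilyloxy)-2,2,5a-trimethyloctahydro-1-benzoxepin-7(2H)-one | CC(C)(C)[Si](C)(C)O[C@H]1CC[C@]2(C)[C@H](CCC(=O)[C@H]2CC=C)OC1(C)C | intermediate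
10 | (3S,5aS,6R,9aS)-6-allyl-3-(tert-butyldimethylsilyloxy)-2,2,5a-trimethyl-7-methylidenedecahydro-1-benzoxepine | CC(C)(C)[Si](C)(C)O[C@H]1CC[C@]2(C)[C@H](CCC(=C)[C@H]2CC=C)OC1(C)C | intermediate
11 | (2E,7S,8S,11S)-7,8:11,12-diepoxy-8,12-dimethyl-1-(bicycle B)tridec-2-en-4-one | CC(C)(C)[Si](C)(C)O[C@H]1CC[C@]2(C)[C@H](CCC(=C)[C@H]2C/C=C/C(=O)CC[C@@H]2O[C@@]2(C)CC[C@@H]2OC2(C)C)OC1(C)C | intermediate
12 | (3Z,7S,8S,11S)-7,8:11,12-diepoxy-8,12-dimethyl-1-(bicycle B)-4-(triethylsilyloxy)tridec-3-ene | CC(C)(C)[Si](C)(C)O[C@H]1CC[C@]2(C)[C@H](CCC(=C)[C@H]2CC/C=C(\O[Si](CC)(CC)CC)CC[C@@H]2O[C@@]2(C)CC[C@@H]2OC2(C)C)OC1(C)C | intermediate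
13 | 1-[(3S,5aS,6S,9aS)-2,2,5a-trimethyl-7-oxo-3-(triethylsilyloxy)decahydro-1-benzoxepin-6-yl]-2-(bicycle B)ethane | CC[Si](CC)(CC)O[C@H]1CC[C@]2(C)[C@H](CCC(=O)[C@H]2CC[C@H]2[C@]3(C)CC[C@H](O[Si](C)(C)C(C)(C)C)C(C)(C)O[C@H]3CCC2=C)OC1(C)C | intermediate
14 | 1-[(3S,5aS,6S,9aS)-3-hydroxy-2,2,5a-trimethyl-7-oxodecahydro-1-benzoxepin-6-yl]-2-(bicycle B)ethane | O[C@H]1CC[C@]2(C)[C@H](CCC(=O)[C@H]2CC[C@H]2[C@]3(C)CC[C@H](O[Si](C)(C)C(C)(C)C)C(C)(C)O[C@H]3CCC2=C)OC1(C)C | intermediate
15 | 1-[(3S,5aS,6S,7R,9aS)-3,7-dihydroxy-2,2,5a,7-tetramethyldecahydro-1-benzoxepin-6-yl]-2-(bicycle B)ethane | O[C@H]1CC[C@]2(C)[C@H](CC[C@@](C)(O)[C@H]2CC[C@H]2[C@]3(C)CC[C@H](O[Si](C)(C)C(C)(C)C)C(C)(C)O[C@H]3CCC2=C)OC1(C)C | intermediate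
16 | 7'-spiro-oxirane of 15 (7'S, oxygen α) | O[C@H]1CC[C@]2(C)[C@H](CC[C@@](C)(O)[C@H]2CC[C@H]2[C@]3(C)CC[C@H](O[Si](C)(C)C(C)(C)C)C(C)(C)O[C@H]3CC[C@]2(C4)O4)OC1(C)C | intermediate
17 | 1-[(3S,5aS,6S,7R,9aS)-3,7-dihydroxy-2,2,5a,7-tetramethyldecahydro-1-benzoxepin-6-yl]-2-[(3'S,5a'S,6'S,7'S,9a'S)-3'-(tert-butyldimethylsilyloxy)-7'-hydroxy-2',2',5a',7'-tetramethyldecahydro-1-benzoxepin-6'-yl]ethane | O[C@H]1CC[C@]2(C)[C@H](CC[C@@](C)(O)[C@H]2CC[C@H]2[C@]3(C)CC[C@H](O[Si](C)(C)C(C)(C)C)C(C)(C)O[C@H]3CC[C@]2(C)O)OC1(C)C | intermediate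
18 | 3,7,7'-tri-O-acetate of 17 | CC(=O)O[C@H]1CC[C@]2(C)[C@H](CC[C@@](C)(OC(C)=O)[C@H]2CC[C@H]2[C@]3(C)CC[C@H](O[Si](C)(C)C(C)(C)C)C(C)(C)O[C@H]3CC[C@]2(C)OC(C)=O)OC1(C)C | intermediate
19 | CNP0169816.1, (3S,5aS,6S,7R,9aS)-6-{2-[(3S,5aS,6S,7S,9aS)-7-acetoxy-3-hydroxy-2,2,5a,7-tetramethyldecahydro-1-benzoxepin-6-yl]ethyl}-2,2,5a,7-tetramethyldecahydro-1-benzoxepine-3,7-diyl diacetate | CC(=O)O[C@H]1CC[C@]2(C)[C@H](CC[C@@](C)(OC(C)=O)[C@H]2CC[C@H]2[C@]3(C)CC[C@H](O)C(C)(C)O[C@H]3CC[C@]2(C)OC(C)=O)OC1(C)C | target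

**Totals and risk**

Total step count: 15. Longest linear sequence: 15 steps (1 → 19; compound 5 re-enters at step 8).

The three steps most likely to fail are 10, 12 and 14.

Step 10 (second cascade on the 45-carbon substrate). The exocyclic alkene of ring system B is the one extra π-nucleophile present and may interfere. The fallback sets out from 10 and comes back at 17 by hydrating that alkene before the union. mCPBA (1.0 equiv, NaHCO3, CH2Cl2, −20 °C) epoxidises the 1,1-disubstituted alkene of 10 in preference to the allyl group, from the α face, to give the spiro-epoxide F1. LiBHEt3 opens it to the allyl tertiary alcohol F2. Cross-metathesis of F2 with 5 under the conditions of step 8 gives the enone F3, and hydrosilylation as in step 9 gives the enol silane F4. The TESOTf cascade on F4, now free of the competing alkene, gives the silyl ether F5, which aqueous acetic acid converts to the keto diol F6. Addition of MeLi/CeCl3 to F6 as in step 11 gives 17.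

Step 12 (face selectivity of the peracid at the exocyclic alkene). The fallback sets out from 15 and comes back at 17 by replacing epoxidation with dihydroxylation. OsO4 (cat.) with N-methylmorpholine N-oxide, which is bulkier and more face-selective, adds from the α face to give the tetraol F7. TsCl in pyridine sulfonylates only the primary hydroxyl to give the tosylate F8. LiBHEt3 then removes the sulfonate (through epoxide 16 formed in the flask or by direct displacement) to give 17.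

Step 14 (acetylation of two tertiary alcohols, one axial and syn to the 5a-methyl). The fallback sets out from 14 and comes back at 18 by acetylating each tertiary oxygen when it is formed. MeLi alone (Et2O, −78 °C) adds to 14, and the two lithium alkoxides are trapped in the same flask with Ac2O to give the diacetate alkene F9. Mukaiyama hydration (Co(acac)2, PhSiH3, O2, i-PrOH/THF), which tolerates esters, delivers oxygen to the tertiary radical from the α face to give the tertiary alcohol F10. This less hindered equatorial alcohol is then acetylated alone (Ac2O, DMAP, Et3N, 40 °C) to give 18.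

**Further compounds**

F1 | step 10 | 7-spiro-oxirane of 10 (oxygen α, allyl intact) | CC(C)(C)[Si](C)(C)O[C@H]1CC[C@]2(C)[C@H](CC[C@](C3)(O3)[C@H]2CC=C)OC1(C)C
F2 | step 10 | (3S,5aS,6S,7S,9aS)-6-allyl-3-(tert-butyldimethylsilyloxy)-2,2,5a,7-tetramethyldecahydro-1-benzoxepin-7-ol | CC(C)(C)[Si](C)(C)O[C@H]1CC[C@]2(C)[C@H](CC[C@](C)(O)[C@H]2CC=C)OC1(C)C
F3 | step 10 | E enone from F2 and 5 (analogue of 11 with 7'α-OH, 7'β-CH3) | CC(C)(C)[Si](C)(C)O[C@H]1CC[C@]2(C)[C@H](CC[C@](C)(O)[C@H]2C/C=C/C(=O)CC[C@@H]2O[C@@]2(C)CC[C@@H]2OC2(C)C)OC1(C)C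
F4 | step 10 | Z triethylsilyl enol ether of F3 (analogue of 12) | CC(C)(C)[Si](C)(C)O[C@H]1CC[C@]2(C)[C@H](CC[C@](C)(O)[C@H]2CC/C=C(\O[Si](CC)(CC)CC)CC[C@@H]2O[C@@]2(C)CC[C@@H]2OC2(C)C)OC1(C)C
F5 | step 10 | tetracyclic ketone with 3-O-triethylsilyl, 7'-OH and 3'-O-TBS | CC[Si](CC)(CC)O[C@H]1CC[C@]2(C)[C@H](CCC(=O)[C@H]2CC[C@H]2[C@]3(C)CC[C@H](O[Si](C)(C)C(C)(C)C)C(C)(C)O[C@H]3CC[C@]2(C)O)OC1(C)C
F6 | step 10 | tetracyclic keto diol (3-OH, 7-oxo, 7'-OH, 3'-O-TBS) | O[C@H]1CC[C@]2(C)[C@H](CCC(=O)[C@H]2CC[C@H]2[C@]3(C)CC[C@H](O[Si](C)(C)C(C)(C)C)C(C)(C)O[C@H]3CC[C@]2(C)O)OC1(C)C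
F7 | step 12 | tetraol: 15 with the 7'-methylidene converted to 7'α-OH and 7'β-CH2OH | O[C@H]1CC[C@]2(C)[C@H](CC[C@@](C)(O)[C@H]2CC[C@H]2[C@]3(C)CC[C@H](O[Si](C)(C)C(C)(C)C)C(C)(C)O[C@H]3CC[C@]2(CO)O)OC1(C)C
F8 | step 12 | primary p-toluenesulfonate of F7 | O[C@H]1CC[C@]2(C)[C@H](CC[C@@](C)(O)[C@H]2CC[C@H]2[C@]3(C)CC[C@H](O[Si](C)(C)C(C)(C)C)C(C)(C)O[C@H]3CC[C@]2(COS(=O)(=O)c4ccc(C)cc4)O)OC1(C)C
F9 | step 14 | 3,7-di-O-acetate of 15 (7'-methylidene, 3'-O-TBS) | CC(=O)O[C@H]1CC[C@]2(C)[C@H](CC[C@@](C)(OC(C)=O)[C@H]2CC[C@H]2[C@]3(C)CC[C@H](O[Si](C)(C)C(C)(C)C)C(C)(C)O[C@H]3CCC2=C)OC1(C)C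
F10 | step 14 | 3,7-di-O-acetate of 17 (free 7'α-OH, 3'-O-TBS) | CC(=O)O[C@H]1CC[C@]2(C)[C@H](CC[C@@](C)(OC(C)=O)[C@H]2CC[C@H]2[C@]3(C)CC[C@H](O[Si](C)(C)C(C)(C)C)C(C)(C)O[C@H]3CC[C@]2(C)O)OC1(C)C
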